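**Retrosynthetic overview**
1. The target comes from desilylation and dioxolane hydrolysis of a protected precursor, which comes from hydroxyl-directed hydrogenation of a 1,1-disubstituted alkene, which in turn comes from stereoretentive oxidation of a tertiary benzylic boronic ester.
2. Key disconnection: the tertiary boronic ester is cut at the aryl–C(quaternary) bond and at the CH2–C(vinyl) bond. This gives a chromen-6-yllithium, isopropenylboronic pinacol ester and a 1-(benzofuran-2-yl)vinyl triflate, joined in one three-component conjunctive coupling.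
3. Feature used: the quaternary carbinol carbon carries chromene C6, CH3, OH and a CH2, and that CH2 is bonded to the CH(CH3) carbon on benzofuran C2. The C(carbinol)–CH2 pair therefore maps onto the two alkene carbons of an isopropenylboron reagent.
4. Fragments: the bromochromene comes from a bromophenol and prenal. The vinyl triflate comes from resacetophenone by iodination, alkynol heteroannulation, oxidation, phenoxide-directed enol triflation, silylation and ketalisation.
5. Ring order: the pyran ring of the chromene is formed first (step 1) and the furan ring of the benzofuran second (step 3). Both benzene rings come from the starting materials and no ring is formed after step 3.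

Key step: step 8

Assumption: the (Rp,Rp) antipode of the MandyPhos ligand is taken to deliver the face drawn; if its sense of induction is the opposite one, the mirror-image ligand is used with no other change.

**Route**

Step 1
Reactants: 1 4-bromo-3-methoxyphenol; 2 3-methylbut-2-enal (prenal)
Product: 3 6-bromo-7-methoxy-2,2-dimethyl-2H-chromene
Conditions: PhB(OH)2 (1 equiv), AcOH, toluene, reflux with azeotropic removal of water
Reagents that add atoms: none
Why: Boronic-acid-templated ortho-condensation of the phenol with the enal gives an ortho-quinone methide that closes by oxa-6π electrocyclisation (phenol/enal chromene annulation); the ortho carbon para to OMe is unhindered and reacts in preference to the carbon between OH and OMe.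

Step 2
Reactants: 4 1-(2,4-dihydroxyphenyl)ethan-1-one (resacetophenone)
Product: 5 1-(2,4-dihydroxy-5-iodophenyl)ethan-1-one
Conditions: ICl (1.0 equiv), AcOH, rt
Reagents that add atoms: iodine monochloride, ClI
Why: Electrophilic aromatic iodination should go to C5, which is para to the chelated 2-hydroxyl, ortho to the 4-hydroxyl and less hindered than C3 between the two oxygens.

Step 3
Reactants: 5 1-(2,4-dihydroxy-5-iodophenyl)ethan-1-one; 6 but-3-yn-2-ol (racemic)
Product: 7 1-[6-hydroxy-2-(1-hydroxyethyl)-1-benzofuran-5-yl]ethan-1-one (racemic)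
Conditions: PdCl2(PPh3)2 (3 mol %), CuI (5 mol %), Et3N, DMF, 60 °C
Reagents that add atoms: none
Why: Sonogashira coupling of the aryl iodide is followed in the same flask by 5-endo-dig addition of the ortho (4-) hydroxyl to the metal-activated alkyne, which closes the furan ring (tandem coupling–heteroannulation); the carbinol centre is racemic and is erased in step 4.

Step 4
Reactants: 7 1-[6-hydroxy-2-(1-hydroxyethyl)-1-benzofuran-5-yl]ethan-1-one
Product: 8 1,1'-(6-hydroxy-1-benzofuran-2,5-diyl)di(ethan-1-one)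
Conditions: MnO2 (activated, excess), CH2Cl2, rt
Reagents that add atoms: none
Why: MnO2 oxidises the activated benzofuran-2-yl carbinol selectively (oxidation of a benzylic-type alcohol) and should leave the hydrogen-bonded acyl phenol untouched.

Step 5
Reactants: 8 1,1'-(6-hydroxy-1-benzofuran-2,5-diyl)di(ethan-1-one)
Product: 10 1-(5-acetyl-6-hydroxy-1-benzofuran-2-yl)ethenyl trifluoromethanesulfonate, via dipotassium phenoxide-enolate 9 (not isolated)
Conditions: KHMDS (2.05 equiv), THF, −78 °C; PhNTf2 (1.0 equiv), −78 to −40 °C; aq NH4Cl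
Reagents that add atoms: N-phenylbis(trifluoromethanesulfonimide), O=S(=O)(N(c1ccccc1)S(=O)(=O)C(F)(F)F)C(F)(F)F
Why: The first equivalent of base gives the chelated phenoxide, which makes the neighbouring C5 acetyl group far less acidic, so the second equivalent should enolise only the C2 acetyl group, and the hard enolate oxygen rather than the delocalised phenoxide is sulfonylated (regioselective enolate O-triflation).

Step 6
Reactants: 10 1-(5-acetyl-6-hydroxy-1-benzofuran-2-yl)ethenyl trifluoromethanesulfonate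
Product: 11 1-[5-acetyl-6-(triisopropylsilyloxy)-1-benzofuran-2-yl]ethenyl trifluoromethanesulfonate
Conditions: TIPSOTf (1.1 equiv), 2,6-lutidine, CH2Cl2, 0 °C
Reagents that add atoms: triisopropylsilyl trifluoromethanesulfonate, CC(C)[Si](C(C)C)(C(C)C)OS(=O)(=O)C(F)(F)F
Why: The reactive silyl triflate with a hindered pyridine base silylates the hydrogen-bonded phenol (silyl ether formation), and the vinyl triflate is inert to these conditions.

Step 7
Reactants: 11 1-[5-acetyl-6-(triisopropylsilyloxy)-1-benzofuran-2-yl]ethenyl trifluoromethanesulfonate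
Product: 12 1-[5-(2-methyl-1,3-dioxolan-2-yl)-6-(triisopropylsilyloxy)-1-benzofuran-2-yl]ethenyl trifluoromethanesulfonate
Conditions: TMSOCH2CH2OTMS (3 equiv), TMSOTf (10 mol %), CH2Cl2, −78 to −20 °C; pyridine quench
Reagents that add atoms: 1,2-bis(trimethylsilyloxy)ethane, C[Si](C)(C)OCCO[Si](C)(C)C
Why: Aprotic silyl-transfer ketalisation, driven by formation of hexamethyldisiloxane, should convert the one remaining ketone into its dioxolane at low temperature, and the acid-stable vinyl triflate and the aryl silyl ether tolerate the catalyst.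

Step 8
Reactants: 3 6-bromo-7-methoxy-2,2-dimethyl-2H-chromene; 13 4,4,5,5-tetramethyl-2-(prop-1-en-2-yl)-1,3,2-dioxaborolane (isopropenylboronic acid pinacol ester); 12 1-[5-(2-methyl-1,3-dioxolan-2-yl)-6-(triisopropylsilyloxy)-1-benzofuran-2-yl]ethenyl trifluoromethanesulfonate
Product: 16 2-[(2R)-2-(7-methoxy-2,2-dimethyl-2H-chromen-6-yl)-4-[5-(2-methyl-1,3-dioxolan-2-yl)-6-(triisopropylsilyloxy)-1-benzofuran-2-yl]pent-4-en-2-yl]-4,4,5,5-tetramethyl-1,3,2-dioxaborolane, via chromen-6-yllithium 14 (not isolated), via lithium boron ate complex 15 (not isolated)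
Conditions: 3, t-BuLi (2.0 equiv), Et2O, −78 °C; 13, −78 °C to rt; evaporate, THF; KOTf (2 equiv), Pd(OAc)2 (3 mol %), (Rp,Rp)-MandyPhos ligand with bis(4-methoxy-3,5-dimethylphenyl)phosphino groups (3.6 mol %), 12 (limiting), 60 °C
Reagents that add atoms: none
Why: Lithium–bromine exchange gives 14, which adds to boron of 13 to give ate complex 15; oxidative addition of triflate 12 to zerovalent palladium (formed from Pd(OAc)2) gives a cationic alkenylpalladium (divalent palladium) species that binds the isopropenyl alkene of 15, the chromenyl group migrates from boron to the alpha carbon anti to palladium, and reductive elimination joins the CH2 to the vinyl carbon. The closest known reaction is the palladium/MandyPhos conjunctive cross-coupling of alpha-substituted alkenylboron ate complexes with triflates, which gives tertiary boronic esters. No ring is closed; two skeletal bonds and one stereocentre are formed. The new quaternary centre has no neighbouring stereocentre, so its (R) configuration is set only by enantioface selection of the alkene by the chiral bisphosphine on palladium. The step needs the metallate shift to outrun direct transmetalation (Suzuki–Miyaura-type coupling) and needs a halide-free cationic palladium; the triflate leaving group, KOTf that precipitates the bromide from the exchange, and the wide-bite-angle ligand secure this. The palladium-bearing CH2 sits next to a quaternary carbon without hydrogen, so beta-hydride elimination cannot compete, and the chromene alkene, ketal and silyl ether are inert.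

Step 9
Reactants: 16 2-[(2R)-2-(7-methoxy-2,2-dimethyl-2H-chromen-6-yl)-4-[5-(2-methyl-1,3-dioxolan-2-yl)-6-(triisopropylsilyloxy)-1-benzofuran-2-yl]pent-4-en-2-yl]-4,4,5,5-tetramethyl-1,3,2-dioxaborolane
Product: 17 (2S)-2-(7-methoxy-2,2-dimethyl-2H-chromen-6-yl)-4-[5-(2-methyl-1,3-dioxolan-2-yl)-6-(triisopropylsilyloxy)-1-benzofuran-2-yl]pent-4-en-2-ol
Conditions: 30% H2O2, 2 M aq NaOH, THF, 0 °C to rt
Reagents that add atoms: hydrogen peroxide, OO
Why: Hydroperoxide adds to boron and the tertiary alkyl group migrates to oxygen with retention (stereoretentive boronic ester oxidation), so (R)-16 gives (S)-17 with only the descriptor changing, while the ketal keeps the aryl ketone out of reach of Dakin-type oxidation.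

Step 10
Reactants: 17 (2S)-2-(7-methoxy-2,2-dimethyl-2H-chromen-6-yl)-4-[5-(2-methyl-1,3-dioxolan-2-yl)-6-(triisopropylsilyloxy)-1-benzofuran-2-yl]pent-4-en-2-ol
Product: 18 (2S,4S)-2-(7-methoxy-2,2-dimethyl-2H-chromen-6-yl)-4-[5-(2-methyl-1,3-dioxolan-2-yl)-6-(triisopropylsilyloxy)-1-benzofuran-2-yl]pentan-2-ol
Conditions: H2 (5 atm), [Rh(nbd)(BINAP)]BF4 (5 mol %, BINAP antipode chosen for the (4S) product), CH2Cl2, rt
Reagents that add atoms: none
Why: The cationic rhodium binds the tertiary hydroxyl and the homoallylic 1,1-disubstituted alkene as a chelate and delivers H2 to the alkene face fixed by the chiral bisphosphine (hydroxyl-directed asymmetric hydrogenation), setting (S) at C4, while the non-chelating hindered chromene alkene and the benzofuran should be reduced far more slowly.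

Step 11
Reactants: 18 (2S,4S)-2-(7-methoxy-2,2-dimethyl-2H-chromen-6-yl)-4-[5-(2-methyl-1,3-dioxolan-2-yl)-6-(triisopropylsilyloxy)-1-benzofuran-2-yl]pentan-2-ol
Product: 20 1-{6-hydroxy-2-[(2S,4S)-4-hydroxy-4-(7-methoxy-2,2-dimethyl-2H-chromen-6-yl)pentan-2-yl]-1-benzofuran-5-yl}ethan-1-one, via free phenol ketal 19 (not isolated)
Conditions: TBAF (1.1 equiv), THF, 0 °C; then AcOH/H2O to pH about 4, rt
Reagents that add atoms: water, O
Why: Fluoride cleaves the aryl silyl ether, and the resulting ortho-hydroxyaryl dioxolane, activated by two ring oxygens, should hydrolyse at an acidity far below that needed to ionise the tertiary benzylic alcohol (desilylation then ketal hydrolysis), so both stereocentres stay untouched.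

**Compound list**
1 | 4-bromo-3-methoxyphenol | COc1cc(O)ccc1Br | starting material
2 | 3-methylbut-2-enal (prenal) | CC(C)=CC=O | starting material
3 | 6-bromo-7-methoxy-2,2-dimethyl-2H-chromene | COc1cc2c(cc1Br)C=CC(C)(C)O2 | intermediate
4 | 1-(2,4-dihydroxyphenyl)ethan-1-one (resacetophenone) | CC(=O)c1ccc(O)cc1O | starting material
5 | 1-(2,4-dihydroxy-5-iodophenyl)ethan-1-one | CC(=O)c1cc(I)c(O)cc1O | intermediate
6 | but-3-yn-2-ol (racemic) | CC(O)C#C | starting material
7 | 1-[6-hydroxy-2-(1-hydroxyethyl)-1-benzofuran-5-yl]ethan-1-one (racemic) | CC(O)c1cc2cc(C(C)=O)c(O)cc2o1 | intermediate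
8 | 1,1'-(6-hydroxy-1-benzofuran-2,5-diyl)di(ethan-1-one) | CC(=O)c1cc2cc(C(C)=O)c(O)cc2o1 | intermediate
9 | dipotassium 5-acetyl-2-(1-oxidoethenyl)-1-benzofuran-6-olate | [K+].[K+].C=C([O-])c1cc2cc(C(C)=O)c([O-])cc2o1 | intermediate
10 | 1-(5-acetyl-6-hydroxy-1-benzofuran-2-yl)ethenyl trifluoromethanesulfonate | C=C(OS(=O)(=O)C(F)(F)F)c1cc2cc(C(C)=O)c(O)cc2o1 | intermediate
11 | 1-[5-acetyl-6-(triisopropylsilyloxy)-1-benzofuran-2-yl]ethenyl trifluoromethanesulfonate | C=C(OS(=O)(=O)C(F)(F)F)c1cc2cc(C(C)=O)c(O[Si](C(C)C)(C(C)C)C(C)C)cc2o1 | intermediate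
12 | 1-[5-(2-methyl-1,3-dioxolan-2-yl)-6-(triisopropylsilyloxy)-1-benzofuran-2-yl]ethenyl trifluoromethanesulfonate | C=C(OS(=O)(=O)C(F)(F)F)c1cc2cc(C3(C)OCCO3)c(O[Si](C(C)C)(C(C)C)C(C)C)cc2o1 | intermediate
13 | 4,4,5,5-tetramethyl-2-(prop-1-en-2-yl)-1,3,2-dioxaborolane (isopropenylboronic acid pinacol ester) | CC(=C)B1OC(C)(C)C(C)(C)O1 | starting material
14 | (7-methoxy-2,2-dimethyl-2H-chromen-6-yl)lithium | COc1cc2c(cc1[Li])C=CC(C)(C)O2 | intermediate
15 | lithium (7-methoxy-2,2-dimethyl-2H-chromen-6-yl)(prop-1-en-2-yl)(pinacolato)borate | [Li+].COc1cc2c(cc1[B-]3(C(C)=C)OC(C)(C)C(C)(C)O3)C=CC(C)(C)O2 | intermediate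
16 | 2-[(2R)-2-(7-methoxy-2,2-dimethyl-2H-chromen-6-yl)-4-[5-(2-methyl-1,3-dioxolan-2-yl)-6-(triisopropylsilyloxy)-1-benzofuran-2-yl]pent-4-en-2-yl]-4,4,5,5-tetramethyl-1,3,2-dioxaborolane | COc1cc2c(cc1[C@@](C)(B3OC(C)(C)C(C)(C)O3)CC(=C)c1cc3cc(C4(C)OCCO4)c(O[Si](C(C)C)(C(C)C)C(C)C)cc3o1)C=CC(C)(C)O2 | intermediate
17 | (2S)-2-(7-methoxy-2,2-dimethyl-2H-chromen-6-yl)-4-[5-(2-methyl-1,3-dioxolan-2-yl)-6-(triisopropylsilyloxy)-1-benzofuran-2-yl]pent-4-en-2-ol | COc1cc2c(cc1[C@@](C)(O)CC(=C)c1cc3cc(C4(C)OCCO4)c(O[Si](C(C)C)(C(C)C)C(C)C)cc3o1)C=CC(C)(C)O2 | intermediate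
18 | (2S,4S)-2-(7-methoxy-2,2-dimethyl-2H-chromen-6-yl)-4-[5-(2-methyl-1,3-dioxolan-2-yl)-6-(triisopropylsilyloxy)-1-benzofuran-2-yl]pentan-2-ol | COc1cc2c(cc1[C@@](C)(O)C[C@H](C)c1cc3cc(C4(C)OCCO4)c(O[Si](C(C)C)(C(C)C)C(C)C)cc3o1)C=CC(C)(C)O2 | intermediate
19 | (2S,4S)-4-[6-hydroxy-5-(2-methyl-1,3-dioxolan-2-yl)-1-benzofuran-2-yl]-2-(7-methoxy-2,2-dimethyl-2H-chromen-6-yl)pentan-2-ol | COc1cc2c(cc1[C@@](C)(O)C[C@H](C)c1cc3cc(C4(C)OCCO4)c(O)cc3o1)C=CC(C)(C)O2 | intermediate
20 | 1-{6-hydroxy-2-[(2S,4S)-4-hydroxy-4-(7-methoxy-2,2-dimethyl-2H-chromen-6-yl)pentan-2-yl]-1-benzofuran-5-yl}ethan-1-one (CNP0233723.1) | COc1cc2c(cc1[C@@](C)(O)C[C@H](C)c1cc3cc(C(C)=O)c(O)cc3o1)C=CC(C)(C)O2 | target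

**Step count**
Total: 11 steps. Longest linear sequence: 10 steps (steps 2 to 11, from resacetophenone); step 1 is the only step off this line.

**Steps most likely to fail**

Step 8. What may go wrong: the ate complex may transfer its aryl or alkenyl group directly to palladium (Suzuki–Miyaura-type coupling) instead of undergoing the metallate shift. Residual bromide may also slow the cationic palladium, and the ortho-substituted migrating aryl group may lower the enantioface selection.
Fallback, from 3 and 12, returning at 16: a stereospecific lithiation–borylation replaces the catalytic coupling.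
- Compound 3 is lithiated (t-BuLi, Et2O, −78 °C) and acylated with N-methoxy-N-methylacetamide to 1-(7-methoxy-2,2-dimethyl-2H-chromen-6-yl)ethan-1-one F1.
- Corey–Bakshi–Shibata reduction with the (S)-methyl oxazaborolidine and BH3·SMe2 should give (1R)-1-(7-methoxy-2,2-dimethyl-2H-chromen-6-yl)ethan-1-ol F2.
- F2 is carbamoylated (N,N-diisopropylcarbamoyl chloride, Et3N, heat) to (1R)-1-(7-methoxy-2,2-dimethyl-2H-chromen-6-yl)ethyl N,N-diisopropylcarbamate F3.
- Separately, 12 is coupled with bis(pinacolboryl)methane (Pd(P(t-Bu)3)2, KOH, dioxane/water, rt) to the allylboronic ester 2-{2-[5-(2-methyl-1,3-dioxolan-2-yl)-6-(triisopropylsilyloxy)-1-benzofuran-2-yl]prop-2-en-1-yl}-4,4,5,5-tetramethyl-1,3,2-dioxaborolane F4.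
- Lithiation of F3 (s-BuLi, Et2O, −78 °C) gives a configurationally stable tertiary benzylic organolithium, which F4 borylates with retention. Warming with MgBr2 in MeOH drives anti 1,2-migration of the allyl group with loss of the carbamate and should give (R)-16.

Step 10. What may go wrong: the chelate may give poor facial selectivity at the acyclic tertiary carbinol, the terminal alkene may isomerise before reduction, the chromene double bond may be reduced competitively, or traces of acid from the cationic catalyst may ionise the tertiary benzylic alcohol.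
Fallback, from 12 and the carbamate F3 described above, returning at 18: the C4 centre is set before the fragments are joined, so no alkene is hydrogenated beside the chromene.
- Compound 12 is methylated (MeMgBr, Fe(acac)3 cat., THF/NMP, −20 °C) to triisopropyl{[5-(2-methyl-1,3-dioxolan-2-yl)-2-(prop-1-en-2-yl)-1-benzofuran-6-yl]oxy}silane F5.
- Copper-hydride-catalysed enantioselective hydroboration (CuCl, NaOt-Bu, DTBM-SEGPHOS antipode chosen for the (S) product, pinacolborane) puts boron on the terminal carbon and hydrogen on the benzofuran-bearing carbon. It should give 2-{(2S)-2-[5-(2-methyl-1,3-dioxolan-2-yl)-6-(triisopropylsilyloxy)-1-benzofuran-2-yl]propyl}-4,4,5,5-tetramethyl-1,3,2-dioxaborolane F6.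
- Lithiated F3 (s-BuLi, Et2O, −78 °C) is borylated with F6, and 1,2-migration of the primary alkyl group gives the saturated tertiary boronic ester 2-[(2R,4S)-2-(7-methoxy-2,2-dimethyl-2H-chromen-6-yl)-4-[5-(2-methyl-1,3-dioxolan-2-yl)-6-(triisopropylsilyloxy)-1-benzofuran-2-yl]pentan-2-yl]-4,4,5,5-tetramethyl-1,3,2-dioxaborolane F7.
- Oxidation of F7 with H2O2/NaOH with retention gives 18.

Step 5. What may go wrong: site selectivity may be lost if the C5 acetyl group is also enolised, the phenoxide oxygen may be sulfonylated, or the dipotassium salt may be too insoluble at low temperature.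
Fallback, from 7, returning at 12: the two acetyl groups are told apart by protecting groups instead of by charge.
- Compound 7 is silylated at the phenol (TIPSCl, imidazole, DMF) to 1-[2-(1-hydroxyethyl)-6-(triisopropylsilyloxy)-1-benzofuran-5-yl]ethan-1-one F8.
- F8 is acetylated at the secondary alcohol (Ac2O, pyridine, DMAP) to 1-[5-acetyl-6-(triisopropylsilyloxy)-1-benzofuran-2-yl]ethyl acetate F9.
- F9 is ketalised at its only ketone (TMSOCH2CH2OTMS, TMSOTf cat., CH2Cl2, −78 to −20 °C) to 1-[5-(2-methyl-1,3-dioxolan-2-yl)-6-(triisopropylsilyloxy)-1-benzofuran-2-yl]ethyl acetate F10.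
- F10 is deacetylated (K2CO3, MeOH, 0 °C) to 1-[5-(2-methyl-1,3-dioxolan-2-yl)-6-(triisopropylsilyloxy)-1-benzofuran-2-yl]ethan-1-ol F11.
- F11 is oxidised (MnO2, CH2Cl2) to 1-[5-(2-methyl-1,3-dioxolan-2-yl)-6-(triisopropylsilyloxy)-1-benzofuran-2-yl]ethan-1-one F12.
- F12 has a single enolisable acetyl group and is triflated (KHMDS, PhNTf2, THF, −78 °C) to 12.

**Further compounds**
F1 | step 8 | 1-(7-methoxy-2,2-dimethyl-2H-chromen-6-yl)ethan-1-one | COc1cc2c(cc1C(C)=O)C=CC(C)(C)O2
F2 | step 8 | (1R)-1-(7-methoxy-2,2-dimethyl-2H-chromen-6-yl)ethan-1-ol | COc1cc2c(cc1[C@@H](C)O)C=CC(C)(C)O2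
F3 | step 8 | (1R)-1-(7-methoxy-2,2-dimethyl-2H-chromen-6-yl)ethyl N,N-diisopropylcarbamate | COc1cc2c(cc1[C@@H](C)OC(=O)N(C(C)C)C(C)C)C=CC(C)(C)O2
F4 | step 8 | 2-{2-[5-(2-methyl-1,3-dioxolan-2-yl)-6-(triisopropylsilyloxy)-1-benzofuran-2-yl]prop-2-en-1-yl}-4,4,5,5-tetramethyl-1,3,2-dioxaborolane | C=C(CB1OC(C)(C)C(C)(C)O1)c1cc2cc(C3(C)OCCO3)c(O[Si](C(C)C)(C(C)C)C(C)C)cc2o1
F5 | step 10 | triisopropyl{[5-(2-methyl-1,3-dioxolan-2-yl)-2-(prop-1-en-2-yl)-1-benzofuran-6-yl]oxy}silane | CC(=C)c1cc2cc(C3(C)OCCO3)c(O[Si](C(C)C)(C(C)C)C(C)C)cc2o1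
F6 | step 10 | 2-{(2S)-2-[5-(2-methyl-1,3-dioxolan-2-yl)-6-(triisopropylsilyloxy)-1-benzofuran-2-yl]propyl}-4,4,5,5-tetramethyl-1,3,2-dioxaborolane | CC1(C)OB(C[C@H](C)c2cc3cc(C4(C)OCCO4)c(O[Si](C(C)C)(C(C)C)C(C)C)cc3o2)OC1(C)C
F7 | step 10 | 2-[(2R,4S)-2-(7-methoxy-2,2-dimethyl-2H-chromen-6-yl)-4-[5-(2-methyl-1,3-dioxolan-2-yl)-6-(triisopropylsilyloxy)-1-benzofuran-2-yl]pentan-2-yl]-4,4,5,5-tetramethyl-1,3,2-dioxaborolane | COc1cc2c(cc1[C@@](C)(B3OC(C)(C)C(C)(C)O3)C[C@H](C)c1cc3cc(C4(C)OCCO4)c(O[Si](C(C)C)(C(C)C)C(C)C)cc3o1)C=CC(C)(C)O2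
F8 | step 5 | 1-[2-(1-hydroxyethyl)-6-(triisopropylsilyloxy)-1-benzofuran-5-yl]ethan-1-one (racemic) | CC(O)c1cc2cc(C(C)=O)c(O[Si](C(C)C)(C(C)C)C(C)C)cc2o1
F9 | step 5 | 1-[5-acetyl-6-(triisopropylsilyloxy)-1-benzofuran-2-yl]ethyl acetate (racemic) | CC(OC(C)=O)c1cc2cc(C(C)=O)c(O[Si](C(C)C)(C(C)C)C(C)C)cc2o1
F10 | step 5 | 1-[5-(2-methyl-1,3-dioxolan-2-yl)-6-(triisopropylsilyloxy)-1-benzofuran-2-yl]ethyl acetate (racemic) | CC(OC(C)=O)c1cc2cc(C3(C)OCCO3)c(O[Si](C(C)C)(C(C)C)C(C)C)cc2o1
F11 | step 5 | 1-[5-(2-methyl-1,3-dioxolan-2-yl)-6-(triisopropylsilyloxy)-1-benzofuran-2-yl]ethan-1-ol (racemic) | CC(O)c1cc2cc(C3(C)OCCO3)c(O[Si](C(C)C)(C(C)C)C(C)C)cc2o1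
F12 | step 5 | 1-[5-(2-methyl-1,3-dioxolan-2-yl)-6-(triisopropylsilyloxy)-1-benzofuran-2-yl]ethan-1-one | CC(=O)c1cc2cc(C3(C)OCCO3)c(O[Si](C(C)C)(C(C)C)C(C)C)cc2o1
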